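## Retrosynthetic overview
1. Denticulatolide comes from its 7-alcohol by acetylation. The 8,11-peroxide is tied transannularly: O to C8 by rear-side opening of a 7,8-epoxide, and O to C11 with the Δ11→Δ12 shift of the presumed ene-type oxygenation.
2. H13 of that ene step is replaced by a stereodefined C13 phosphate. This programmes the regiochemistry, C11 and the 12Z geometry, which a singlet-oxygen ene reaction on an 11E-trisubstituted olefin would not deliver.
3. The epoxide comes from catalyst-controlled epoxidation of Δ7, the only electron-rich olefin left in a 13-oxygenated cembranolide.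
4. The 14-membered ring and the cis-lactone are made in one closure of C1–C2, the bond the cembrane cyclase makes, from a C20 chain built from farnesyl acetate, an allyl unit and methyl 2-(bromomethyl)acrylate.
5. Ring order: carbocycle and γ-lactone together, then oxirane, then 1,2-dioxane.

Assumption: cembrane numbering is used (C1 = ring CH bearing C15, C2 = lactone OCH, C7 = CHOAc, C8 and C11 = peroxide carbons, C12=C13 = the Z olefin), and farnesyl acetate is bought as the pure 2E,6E isomer.

## Route

Step 1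
Reactants: 1 (2E,6E)-farnesyl acetate
Product: 2 (2E,6E,10E)-3,7,11-trimethyl-12-oxododeca-2,6,10-trien-1-yl acetate
Conditions: SeO2 (1.2 equiv), dioxane–H2O 20:1, 80 °C
Reagents that add atoms: selenium dioxide, O=[Se]=O
Why: Riley allylic oxidation (ene reaction then [2,3]-sigmatropic shift) picks the terminal, most electron-rich trisubstituted olefin and its E-methyl group and runs on to the (E)-enal, the 2,3-olefin being deactivated by the allylic acetate, and no stereocentre is formed.

Step 2
Reactants: 2 (2E,6E,10E)-3,7,11-trimethyl-12-oxododeca-2,6,10-trien-1-yl acetate; 3 allylboronic acid pinacol ester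
Product: 5 (2E,6E,10E,12R)-3,7,11-trimethylpentadeca-2,6,10,14-tetraene-1,12-diol, via borate ester 4 (not isolated)
Conditions: 3 (1.3 equiv), (R)-3,3'-bis(2,4,6-triisopropylphenyl)-1,1'-binaphthyl-2,2'-diyl hydrogen phosphate (5 mol %), toluene, −30 °C; then K2CO3 (0.2 equiv), MeOH, rt
Reagents that add atoms: allylboronic acid pinacol ester (3), C=CCB1OC(C)(C)C(C)(C)O1
Why: Chiral-phosphoric-acid-catalysed allylboration through a closed six-membered transition state adds allyl to one carbonyl face and sets C13 (chain C12) as R, the sense established for aryl and alkenyl aldehydes with the R acid, and catalytic methoxide then transesterifies borate and acetate in the same flask.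

Step 3
Reactants: 5 (2E,6E,10E,12R)-3,7,11-trimethylpentadeca-2,6,10,14-tetraene-1,12-diol
Product: 6 (2E,6E,10E,12R)-12-hydroxy-3,7,11-trimethylpentadeca-2,6,10,14-tetraenal
Conditions: 2,2,6,6-tetramethylpiperidine-1-oxyl (10 mol %), PhI(OAc)2 (1.05 equiv), CH2Cl2, 0 °C to rt
Reagents that add atoms: none
Why: Oxoammonium (TEMPO) oxidation is sterically selective for the primary allylic alcohol over the hindered secondary one, does not isomerise the 2E olefin and touches no stereocentre.

Step 4
Reactants: 6 (2E,6E,10E,12R)-12-hydroxy-3,7,11-trimethylpentadeca-2,6,10,14-tetraenal; 7 methyl 2-(bromomethyl)acrylate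
Product: 8 methyl (2Z,5R,6E,10E,14E)-2-(bromomethyl)-5-hydroxy-6,10,14-trimethyl-16-oxohexadeca-2,6,10,14-tetraenoate
Conditions: 7 (5 equiv), second-generation Hoveyda–Grubbs catalyst (5 mol %), 1,4-benzoquinone (10 mol %), CH2Cl2, 40 °C; used at once
Reagents that add atoms: methyl 2-(bromomethyl)acrylate (7), C=C(CBr)C(=O)OC
Why: Olefin cross-metathesis, in which the monosubstituted olefin is the only metathesis-active alkene of 6 (all others are trisubstituted) and couples with the excess methacrylate-type partner as terminal olefins do with methacrylates, placing C14 trans to the ester and leaving C13 untouched.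

Step 5
Reactants: 8 methyl (2Z,5R,6E,10E,14E)-2-(bromomethyl)-5-hydroxy-6,10,14-trimethyl-16-oxohexadeca-2,6,10,14-tetraenoate
Product: 10 (1S,2S,3E,7E,11E,13R)-13-hydroxycembra-3,7,11,15(17)-tetraen-16,2-olide, via silyl ether 9 (not isolated)
Conditions: CrCl2 (15 mol %), C2-symmetric 1,8-bis(4-isopropyl-4,5-dihydrooxazol-2-yl)-3,6-diphenyl-9H-carbazole (18 mol %, enantiomer giving (1S,2S)-10), iPr2NEt (30 mol %), Mn (3 equiv), Me3SiCl (2 equiv), THF, 8 added over 20 h (final 2 mM), rt; then 1 M HCl, THF, rt
Reagents that add atoms: chlorotrimethylsilane, C[Si](C)(C)Cl (its silyl group is in 9 only)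
Why: Proposed new method: an intramolecular, ligand-controlled Nozaki–Hiyama–Kishi-type 2-(alkoxycarbonyl)allylation in which divalent chromium inserts into the allylic bromide, the allylchromium (C14 cis to CH2Cr) attacks the enal through C1 in a chair transition state to give the syn adduct, the chiral bis(oxazoline) fixes the aldehyde face so that C1 and C2 come out S,S (the ligand's two antipodes are equally available), and acid then removes the silyl group and closes the cis-lactone, the closest known reactions being the intermolecular chromium-catalysed enantioselective synthesis of α-methylene-γ-butyrolactones and CrCl2 closures of 14-membered cembranoid rings at this same C1–C2 bond, with any wrong diastereomer separable because C13 is already fixed.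

Step 6
Reactants: 10 (1S,2S,3E,7E,11E,13R)-13-hydroxycembra-3,7,11,15(17)-tetraen-16,2-olide
Product: 11 (1S,2S,3E,7E,11E,13R)-13-(diethoxyphosphoryloxy)cembra-3,7,11,15(17)-tetraen-16,2-olide
Conditions: (EtO)2P(O)Cl (1.5 equiv), pyridine (3 equiv), 4-(dimethylamino)pyridine (10 mol %), CH2Cl2, 0 °C
Reagents that add atoms: diethyl chlorophosphate, CCOP(=O)(Cl)OCC
Why: O-Phosphorylation with retention at C13 installs the type of leaving group that terpene biosynthesis itself uses and at the same time deactivates the 11,12-olefin towards the next oxidation.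

Step 7
Reactants: 11 (1S,2S,3E,7E,11E,13R)-13-(diethoxyphosphoryloxy)cembra-3,7,11,15(17)-tetraen-16,2-olide
Product: 12 (1S,2S,3E,7S,8S,11E,13R)-13-(diethoxyphosphoryloxy)-7,8-epoxycembra-3,11,15(17)-trien-16,2-olide
Conditions: 1,2:4,5-di-O-isopropylidene-β-L-erythro-2,3-hexodiulo-2,6-pyranose (30 mol %), KHSO5 (as Oxone, 1.4 equiv), K2CO3, Bu4NHSO4 (cat.), MeCN–CH2(OMe)2–aq Na2B4O7 buffer, 0 °C
Reagents that add atoms: potassium peroxymonosulfate, [K+].[O-]S(=O)(=O)OO
Why: Shi asymmetric epoxidation, in which the chiral dioxirane of the L-series ketone attacks the only electron-rich olefin left (Δ3 and Δ11 carry allylic acyloxy or phosphoryloxy groups and the acrylate is electron-poor) through the spiro transition state and gives the trans (7S,8S)-epoxide, the mirror image of the R,R sense known for the D-fructose-derived ketone with E-trisubstituted olefins.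

Step 8
Reactants: 12 (1S,2S,3E,7S,8S,11E,13R)-13-(diethoxyphosphoryloxy)-7,8-epoxycembra-3,11,15(17)-trien-16,2-olide
Product: 13 (1S,2S,3E,7S,8R,11E,13R)-13-(diethoxyphosphoryloxy)-8-hydroperoxy-7-hydroxycembra-3,11,15(17)-trien-16,2-olide
Conditions: H2O2 (anhydrous, 3 M in Et2O, 15 equiv), H3PMo12O40 (5 mol %), Et2O, 0 °C
Reagents that add atoms: hydrogen peroxide, OO
Why: Acid-catalysed perhydrolysis of an epoxide, in which the heteropolyacid activates the oxirane and H2O2 attacks the tertiary carbon C8 from the rear (borderline SN2) so that C8 is inverted to R while C7 keeps its S-configured oxygen, no internal oxygen nucleophile being able to reach C8.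

Step 9
Reactants: 13 (1S,2S,3E,7S,8R,11E,13R)-13-(diethoxyphosphoryloxy)-8-hydroperoxy-7-hydroxycembra-3,11,15(17)-trien-16,2-olide
Product: 15 denticulatolide, via deacetyl alcohol 14 (not isolated)
Conditions: Cs2CO3 (1.0 equiv), MeCN, −20 to 0 °C; then Ac2O (1.5 equiv), 4-(dimethylamino)pyridine (5 mol %), 0 °C
Reagents that add atoms: acetic anhydride, CC(=O)OC(C)=O
Why: Proposed new method: the caesium salt of the tertiary hydroperoxide (pKa near 12, so the C7 alcohol stays protonated) attacks C11 in a transannular 6-exo SN2' displacement of the C13 phosphate (direct SN2 would need an eight-membered ring holding an E olefin), which copies the O-to-C11 bonding and Δ11→Δ12 shift of the presumed ene-type oxygenation but with a stereodefined leaving group in place of H13, and since an anionic nucleophile is expected to follow the anti course, the 13R phosphate reacts through the transition state that keeps H13 beside the C12 methyl group and C14 inside (the same 1,2-allylic strain that makes [2,3]-Wittig shifts of 2-methylallyl ethers Z-selective) and so delivers oxygen to the face of C11 that gives 11S, the 12Z olefin and the less strained cis-bridged dioxane together, the closest known reactions being base-mediated cyclisations of hydroperoxides onto halides or sulfonates to 1,2-dioxanes and SN2' ring closures of alkoxides, after which the free C7 alcohol is acetylated in the same flask.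

## Compound list
1 | (2E,6E)-farnesyl acetate | CC(C)=CCC/C(C)=C/CC/C(C)=C/COC(C)=O | starting material
2 | (2E,6E,10E)-3,7,11-trimethyl-12-oxododeca-2,6,10-trien-1-yl acetate | O=C/C(C)=C/CC/C(C)=C/CC/C(C)=C/COC(C)=O | intermediate
3 | allylboronic acid pinacol ester | C=CCB1OC(C)(C)C(C)(C)O1 | starting material
4 | (2E,6E,10E,12R)-3,7,11-trimethyl-12-(4,4,5,5-tetramethyl-1,3,2-dioxaborolan-2-yloxy)pentadeca-2,6,10,14-tetraen-1-yl acetate | C=CC[C@@H](OB1OC(C)(C)C(C)(C)O1)/C(C)=C/CC/C(C)=C/CC/C(C)=C/COC(C)=O | intermediate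
5 | (2E,6E,10E,12R)-3,7,11-trimethylpentadeca-2,6,10,14-tetraene-1,12-diol | C=CC[C@@H](O)/C(C)=C/CC/C(C)=C/CC/C(C)=C/CO | intermediate
6 | (2E,6E,10E,12R)-12-hydroxy-3,7,11-trimethylpentadeca-2,6,10,14-tetraenal | C=CC[C@@H](O)/C(C)=C/CC/C(C)=C/CC/C(C)=C/C=O | intermediate
7 | methyl 2-(bromomethyl)acrylate | C=C(CBr)C(=O)OC | starting material
8 | methyl (2Z,5R,6E,10E,14E)-2-(bromomethyl)-5-hydroxy-6,10,14-trimethyl-16-oxohexadeca-2,6,10,14-tetraenoate | COC(=O)/C(CBr)=C/C[C@@H](O)/C(C)=C/CC/C(C)=C/CC/C(C)=C/C=O | intermediate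
9 | methyl 2-[(1S,2S,3E,7E,11E,13R)-13-hydroxy-4,8,12-trimethyl-2-(trimethylsilyloxy)cyclotetradeca-3,7,11-trien-1-yl]acrylate | COC(=O)C(=C)[C@@H]1C[C@@H](O)/C(C)=C/CC/C(C)=C/CC/C(C)=C/[C@@H]1O[Si](C)(C)C | intermediate
10 | (1S,2S,3E,7E,11E,13R)-13-hydroxycembra-3,7,11,15(17)-tetraen-16,2-olide | C=C1C(=O)O[C@H]2/C=C(\C)CC/C=C(\C)CC/C=C(\C)[C@H](O)C[C@@H]12 | intermediate
11 | (1S,2S,3E,7E,11E,13R)-13-(diethoxyphosphoryloxy)cembra-3,7,11,15(17)-tetraen-16,2-olide | C=C1C(=O)O[C@H]2/C=C(\C)CC/C=C(\C)CC/C=C(\C)[C@H](OP(=O)(OCC)OCC)C[C@@H]12 | intermediate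
12 | (1S,2S,3E,7S,8S,11E,13R)-13-(diethoxyphosphoryloxy)-7,8-epoxycembra-3,11,15(17)-trien-16,2-olide | C=C1C(=O)O[C@H]2/C=C(\C)CC[C@@H]3O[C@@]3(C)CC/C=C(\C)[C@H](OP(=O)(OCC)OCC)C[C@@H]12 | intermediate
13 | (1S,2S,3E,7S,8R,11E,13R)-13-(diethoxyphosphoryloxy)-8-hydroperoxy-7-hydroxycembra-3,11,15(17)-trien-16,2-olide | C=C1C(=O)O[C@H]2/C=C(\C)CC[C@H](O)[C@@](OO)(C)CC/C=C(\C)[C@H](OP(=O)(OCC)OCC)C[C@@H]12 | intermediate
14 | (1S,2S,3E,7S,8R,11S,12Z)-8,11-epidioxy-7-hydroxycembra-3,12,15(17)-trien-16,2-olide (7-O-deacetyldenticulatolide) | C=C1C(=O)O[C@H]2/C=C(\C)CC[C@H](O)[C@@]3(C)CC[C@H](OO3)/C(C)=C\C[C@@H]12 | intermediate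
15 | denticulatolide, (1S,2S,3E,7S,8R,11S,12Z)-7-acetoxy-8,11-epidioxycembra-3,12,15(17)-trien-16,2-olide | C=C1C(=O)O[C@H]2/C=C(\C)CC[C@H](OC(C)=O)[C@@]3(C)CC[C@H](OO3)/C(C)=C\C[C@@H]12 | target

## Step count and main risks
Total step count: 9. Longest linear sequence: 9 (from 1).

**Step 9 (most likely to fail).**
- Under base the β-hydroxy hydroperoxide may fragment at C7–C8.
- The phosphate may be too slow a leaving group.
- A syn course would pair 11S with the 12E olefin.

**Step 5.**
- High-dilution catalytic turnover and ligand control inside a 14-membered transition state are untested.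
- Fallback (sets out from 6, comes back at 12): it moves the stereocontrol to the substrate and changes the order of events.
- Epoxidising 6 as in step 7 gives (2E,6S,7S,10E,12R)-6,7-epoxy-12-hydroxy-3,7,11-trimethylpentadeca-2,10,14-trienal F1.
- Cross-metathesis with 7 gives methyl (2Z,5R,6E,10S,11S,14E)-2-(bromomethyl)-10,11-epoxy-5-hydroxy-6,10,14-trimethyl-16-oxohexadeca-2,6,14-trienoate F2.
- Stoichiometric CrCl2 in THF at high dilution closes C1–C2 under the bias of the remote epoxide and the C13 carbinol, a control element known for cembranoid closures. This gives, after separation, (1S,2S,3E,7S,8S,11E,13R)-7,8-epoxy-13-hydroxycembra-3,11,15(17)-trien-16,2-olide F3, which is phosphorylated as in step 6 to 12.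

**Step 4.**
- The hindered, electron-poor bromomethyl acrylate may cross-metathesise poorly.
- The δ-hydroxy allylic bromide 8 may cyclise to a dihydropyran.
- Fallback (sets out from 6, comes back at 10): it carries C16 at the alcohol level and oxidises it late, as the biosynthesis does.
- Metathesis of 6 with commercial 2-methylenepropane-1,3-diyl diacetate gives (5R,6E,10E,14E)-2-(acetoxymethyl)-5-hydroxy-6,10,14-trimethyl-16-oxohexadeca-2,6,10,14-tetraen-1-yl acetate F4.
- Pd(PPh3)4 with Et2Zn turns one allylic acetate into an allylzinc that closes C1–C2, giving after separation of diastereomers 2-[(1S,2S,3E,7E,11E,13R)-2,13-dihydroxy-4,8,12-trimethylcyclotetradeca-3,7,11-trien-1-yl]allyl acetate F5.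
- K2CO3 in MeOH gives (1S,2S,3E,7E,11E,13R)-1-(3-hydroxyprop-1-en-2-yl)-4,8,12-trimethylcyclotetradeca-3,7,11-triene-2,13-diol F6.
- 2,2,6,6-Tetramethylpiperidine-1-oxyl with PhI(OAc)2 then oxidises the primary allylic alcohol through the lactol to lactone 10.

## Further compounds
F1 | step 5 | (2E,6S,7S,10E,12R)-6,7-epoxy-12-hydroxy-3,7,11-trimethylpentadeca-2,10,14-trienal | C=CC[C@@H](O)/C(C)=C/CC[C@]1(C)O[C@H]1CC/C(C)=C/C=O
F2 | step 5 | methyl (2Z,5R,6E,10S,11S,14E)-2-(bromomethyl)-10,11-epoxy-5-hydroxy-6,10,14-trimethyl-16-oxohexadeca-2,6,14-trienoate | COC(=O)/C(CBr)=C/C[C@@H](O)/C(C)=C/CC[C@]1(C)O[C@H]1CC/C(C)=C/C=O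
F3 | step 5 | (1S,2S,3E,7S,8S,11E,13R)-7,8-epoxy-13-hydroxycembra-3,11,15(17)-trien-16,2-olide | C=C1C(=O)O[C@H]2/C=C(\C)CC[C@@H]3O[C@@]3(C)CC/C=C(\C)[C@H](O)C[C@@H]12
F4 | step 4 | (5R,6E,10E,14E)-2-(acetoxymethyl)-5-hydroxy-6,10,14-trimethyl-16-oxohexadeca-2,6,10,14-tetraen-1-yl acetate | CC(=O)OCC(COC(C)=O)=CC[C@@H](O)/C(C)=C/CC/C(C)=C/CC/C(C)=C/C=O
F5 | step 4 | 2-[(1S,2S,3E,7E,11E,13R)-2,13-dihydroxy-4,8,12-trimethylcyclotetradeca-3,7,11-trien-1-yl]allyl acetate | C=C(COC(C)=O)[C@@H]1C[C@@H](O)/C(C)=C/CC/C(C)=C/CC/C(C)=C/[C@@H]1O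
F6 | step 4 | (1S,2S,3E,7E,11E,13R)-1-(3-hydroxyprop-1-en-2-yl)-4,8,12-trimethylcyclotetradeca-3,7,11-triene-2,13-diol | C=C(CO)[C@@H]1C[C@@H](O)/C(C)=C/CC/C(C)=C/CC/C(C)=C/[C@@H]1O
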